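**Retrosynthetic overview**

1. Numbering as in germacrane (ring C1–C10; methyls on C4 and C10, isopropyl on C7, ester O on C8, OH on C6, oxirane on C4/C5). Endgame disconnections: oxirane by C6–OH-directed epoxidation of the (Z)-C4=C5 olefin; C6–OH from a C6–B(pin) group; aroyl ester on a C8 carbinol that comes from a C8 ketone.
2. Enabling feature: at the C8-ketone level the ring holds the γ,δ-unsaturated ketone array O=C8–C7–C6–C5=C4, and the other five ring atoms (C9, C10, C1, C2, C3) link C8 back to C4. C6–C7 is therefore the σ-bond of a Claisen rearrangement whose allyl vinyl ether C7=C8–O–C4–C5=C6 has O, C8 and C4 inside an eight-membered oxocene ring (O, C8, C9, C10, C1, C2, C3, C4).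
3. Key disconnection: C6–C7, by Claisen ring expansion of the oxocene (8 atoms) to a cyclodeca-4,8-dienone (10 atoms). This sets C6, C7 and the (Z)-C4=C5 olefin from the single C4 stereocentre; the (Z)-C10=C1 olefin is already fixed by the eight-membered ring.
4. Oxocene from an eight-membered lactone: exocyclic (Z)-isobutylidene by Takai–Utimoto alkylidenation, (E)-alkenylboronate by Takai olefination of a C5 aldehyde, lactone by ring-closing metathesis of a 3-methylbut-3-enoate, C4 from (R)-2-methylglycidol.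
5. Ring order: eight-membered lactone (step 4) → ten-membered carbocycle (step 9) → oxirane (step 13); the aryl ring is bought.

Key step: step 9

Assumption: (R)-2-methylglycidol (the asymmetric epoxidation product of 2-methylprop-2-en-1-ol) is taken as a purchasable enantiopure building block; position numbers in the Why lines are germacrane numbers.

**Route**

Step 1
Reactants: 1 (R)-2-methylglycidol
Product: 2 triethyl{[(2S)-2-methyloxiran-2-yl]methoxy}silane
Conditions: Et3SiCl, imidazole, CH2Cl2, 0 °C
Reagents that add atoms: chlorotriethylsilane CC[Si](Cl)(CC)CC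
Why: Imidazole-promoted O-silylation of the primary alcohol masks the future C5 oxygen; the quaternary carbon (future C4) is untouched, and the change of descriptor from R to S only reflects new CIP priorities.

Step 2
Reactants: 2 triethyl{[(2S)-2-methyloxiran-2-yl]methoxy}silane; 3 allylmagnesium chloride
Product: 4 (2S)-2-methyl-1-[(triethylsilyl)oxy]hex-5-en-2-ol
Conditions: CuI (10 mol%), THF, −30 → 0 °C; NH4Cl (aq.)
Reagents that add atoms: none
Why: Copper-catalysed SN2 ring opening of the 2,2-disubstituted epoxide at its CH2 terminus by the allyl Grignard reagent adds C1–C3 and frees the tertiary C4–OH without touching the stereocentre.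

Step 3
Reactants: 4 (2S)-2-methyl-1-[(triethylsilyl)oxy]hex-5-en-2-ol; 5 3-methylbut-2-enoyl chloride
Product: 7 (2S)-2-methyl-1-[(triethylsilyl)oxy]hex-5-en-2-yl 3-methylbut-3-enoate, via isopropenylketene 6 (not isolated)
Conditions: Et3N, DMAP (cat.), CH2Cl2, −20 °C → rt
Reagents that add atoms: none
Why: Dehydrochlorination of 5 by Et3N gives vinylketene 6, and its DMAP-assisted addition to the hindered tertiary alcohol followed by α-protonation of the dienolate should give the deconjugated β,γ-unsaturated ester (ketene acylation).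

Step 4
Reactants: 7 (2S)-2-methyl-1-[(triethylsilyl)oxy]hex-5-en-2-yl 3-methylbut-3-enoate
Product: 8 (4Z,8S)-4,8-dimethyl-8-{[(triethylsilyl)oxy]methyl}-3,6,7,8-tetrahydro-2H-oxocin-2-one
Conditions: second-generation Hoveyda–Grubbs catalyst (10 mol%), 1,4-benzoquinone (20 mol%), PhMe (2 mM), 80 °C
Reagents that add atoms: none
Why: Ring-closing olefin metathesis between the monosubstituted and the 1,1-disubstituted olefin at high dilution, helped by the geminal substitution at C4, should close the eight-membered lactone, in which ring size forces the (Z) geometry of the trisubstituted C10=C1 olefin.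

Step 5
Reactants: 8 (4Z,8S)-4,8-dimethyl-8-{[(triethylsilyl)oxy]methyl}-3,6,7,8-tetrahydro-2H-oxocin-2-one
Product: 9 (2S,5Z)-2,6-dimethyl-8-oxo-3,4,7,8-tetrahydro-2H-oxocine-2-carbaldehyde
Conditions: (COCl)2, DMSO, CH2Cl2, −78 → −30 °C; then Et3N, −78 °C → rt
Reagents that add atoms: none
Why: Swern oxidation applied directly to the primary triethylsilyl ether (oxidative desilylation) should give the C5 aldehyde in one operation, and its quaternary α-carbon cannot epimerise.

Step 6
Reactants: 9 (2S,5Z)-2,6-dimethyl-8-oxo-3,4,7,8-tetrahydro-2H-oxocine-2-carbaldehyde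
Product: 10 (4Z,8S)-4,8-dimethyl-8-[(E)-2-(4,4,5,5-tetramethyl-1,3,2-dioxaborolan-2-yl)ethenyl]-3,6,7,8-tetrahydro-2H-oxocin-2-one
Conditions: Cl2CHB(pin), CrCl2, LiI, THF, 25 °C
Reagents that add atoms: 2-(dichloromethyl)-4,4,5,5-tetramethyl-1,3,2-dioxaborolane ClC(Cl)B1OC(C)(C)C(C)(C)O1
Why: Takai olefination with the geminal dichromium reagent made from the dichloromethylboronate should convert the aldehyde into the (E)-alkenylboronate (E-selective addition–elimination) under non-basic conditions that spare the lactone and its acidic C9 methylene.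

Step 7
Reactants: 11 isobutyraldehyde
Product: 12 1,1-dibromo-2-methylpropane
Conditions: P(OPh)3, Br2, CH2Cl2, −78 °C → rt
Reagents that add atoms: bromine BrBr
Why: Deoxygenative geminal dibromination of the aldehyde by the bromophosphorane formed from P(OPh)3 and Br2 (Appel-type activation of the carbonyl oxygen) supplies the isobutylidene donor.

Step 8
Reactants: 10 (4Z,8S)-4,8-dimethyl-8-[(E)-2-(4,4,5,5-tetramethyl-1,3,2-dioxaborolan-2-yl)ethenyl]-3,6,7,8-tetrahydro-2H-oxocin-2-one; 12 1,1-dibromo-2-methylpropane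
Product: 14 (2Z,4Z,8S)-4,8-dimethyl-2-(2-methylpropylidene)-8-[(E)-2-(4,4,5,5-tetramethyl-1,3,2-dioxaborolan-2-yl)ethenyl]-3,6,7,8-tetrahydro-2H-oxocine, via geminal dizinc reagent 13 (not isolated)
Conditions: Zn, TiCl4, TMEDA, PbCl2 (cat.), THF, 25 °C; K2CO3 (aq.) work-up, basic Al2O3
Reagents that add atoms: none
Why: Takai–Utimoto alkylidenation of the lactone carbonyl by the titanium-activated geminal dizinc reagent should give the exocyclic enol ether with isopropyl cis to the ring oxygen, the (Z) isomer that this reaction gives with esters and that avoids allylic strain with C9H2; work-up is kept basic because acid would move the double bond into the ring.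

Step 9
Reactants: 14 (2Z,4Z,8S)-4,8-dimethyl-2-(2-methylpropylidene)-8-[(E)-2-(4,4,5,5-tetramethyl-1,3,2-dioxaborolan-2-yl)ethenyl]-3,6,7,8-tetrahydro-2H-oxocine
Product: 15 (2R,3S,4Z,8Z)-5,9-dimethyl-2-(propan-2-yl)-3-(4,4,5,5-tetramethyl-1,3,2-dioxaborolan-2-yl)cyclodeca-4,8-dien-1-one
Conditions: PhMe (0.01 M), 2,6-di-tert-butyl-4-methylpyridine (10 mol%), silylated sealed tube, 110 °C
Reagents that add atoms: none
Why: Concerted suprafacial [3,3]-sigmatropic (aliphatic Claisen) rearrangement of the allyl vinyl ether C7=C8–O–C4–C5=C6: the ring bond O–C4 breaks while C6–C7 forms, and the ring oxygen becomes the exocyclic C8 carbonyl oxygen, which makes the step irreversible. The closest known reaction types are the two-carbon Claisen ring expansion of 2-methylene-6-vinyltetrahydropyrans to cyclooct-4-enones and Claisen rearrangements of 3-borylallyl ethers that give α-substituted allylboronates. The ten-membered carbocycle is closed by ring expansion: the new C6–C7 bond joins the two exocyclic olefin termini across the oxocene through a chair-like six-membered transition state bridged by C9–C10=C1–C2–C3 (a bicyclo[5.3.1] array), so the eight ring atoms less oxygen plus C5, C6 and C7 make the ten-membered ring. C6 and C7 are set by that chair under control of the C4 stereocentre: the five-atom tether can only span the pseudo-axial position at C4 (methyl equatorial), which fixes the chair and its face, gives the (Z)-C4=C5 olefin, and places the (Z)-enol-ether isopropyl axial and the (E)-boryl group equatorial, so that H-6 and H-7 end up cis (6S,7R in 15, the spatial arrangement of the target) while the C4 chirality is transferred and erased. The step needs chair over boat, no acid-catalysed shift of the exocyclic enol-ether double bond or ionisation of the tertiary allylic C4–O bond, and no follow-up reaction; the short tether and the lack of 1,3-diaxial partners for the axial isopropyl favour the chair, the hindered pyridine and silylated glass exclude acid, 110 °C stays below the range of the boat Cope rearrangement of the (Z,Z)-1,5-diene, and allylboration of the new ketone by the C6 boronate would need a norbornane-like boat and should not compete.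

Step 10
Reactants: 15 (2R,3S,4Z,8Z)-5,9-dimethyl-2-(propan-2-yl)-3-(4,4,5,5-tetramethyl-1,3,2-dioxaborolan-2-yl)cyclodeca-4,8-dien-1-one
Product: 16 (1R,2R,3S,4Z,8Z)-5,9-dimethyl-2-(propan-2-yl)-3-(4,4,5,5-tetramethyl-1,3,2-dioxaborolan-2-yl)cyclodeca-4,8-dien-1-ol
Conditions: i-Bu2AlH, CH2Cl2, −78 °C; Rochelle salt (aq.)
Reagents that add atoms: none
Why: Hydride addition to the C8 ketone under Felkin–Anh control (the C6–C7 ring bond carrying the bulky boronate lies anti to the incoming hydride, which passes H-7, the same sense as peripheral attack on the medium ring) should set C8 with its oxygen cis to the isopropyl group, as in the target.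

Step 11
Reactants: 16 (1R,2R,3S,4Z,8Z)-5,9-dimethyl-2-(propan-2-yl)-3-(4,4,5,5-tetramethyl-1,3,2-dioxaborolan-2-yl)cyclodeca-4,8-dien-1-ol; 17 3,4,5-trimethoxybenzoyl chloride
Product: 18 (1R,2R,3S,4Z,8Z)-5,9-dimethyl-2-(propan-2-yl)-3-(4,4,5,5-tetramethyl-1,3,2-dioxaborolan-2-yl)cyclodeca-4,8-dien-1-yl 3,4,5-trimethoxybenzoate
Conditions: DMAP, Et3N, CH2Cl2, 0 °C → rt
Reagents that add atoms: none
Why: DMAP-catalysed acylation (nucleophilic catalysis) of the only free hydroxyl, C8–OH; the C6 oxygen is still masked as the boronate, which settles the differentiation of the 6,8-diol.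

Step 12
Reactants: 18 (1R,2R,3S,4Z,8Z)-5,9-dimethyl-2-(propan-2-yl)-3-(4,4,5,5-tetramethyl-1,3,2-dioxaborolan-2-yl)cyclodeca-4,8-dien-1-yl 3,4,5-trimethoxybenzoate
Product: 19 (1R,2S,3S,4Z,8Z)-3-hydroxy-5,9-dimethyl-2-(propan-2-yl)cyclodeca-4,8-dien-1-yl 3,4,5-trimethoxybenzoate
Conditions: H2O2 (30% aq.), NaHCO3, THF/H2O, 0 °C → rt
Reagents that add atoms: hydrogen peroxide OO
Why: Oxidation of the allylic C–B bond by hydroperoxide (1,2-migration of C6 from boron to oxygen) proceeds with retention at C6 and without allylic transposition, and the bicarbonate buffer should keep the aroyl group from migrating to the new 1,3-syn hydroxyl.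

Step 13
Reactants: 19 (1R,2S,3S,4Z,8Z)-3-hydroxy-5,9-dimethyl-2-(propan-2-yl)cyclodeca-4,8-dien-1-yl 3,4,5-trimethoxybenzoate
Product: 20 (1(10)Z,4R,5S,6R,7S,8R)-4,5-epoxy-6-hydroxygermacr-1(10)-en-8-yl 3,4,5-trimethoxybenzoate (target)
Conditions: Ti(OiPr)4 (20 mol%), t-BuOOH (in decane), 4 Å MS, CH2Cl2, −20 °C
Reagents that add atoms: tert-butyl hydroperoxide CC(C)(C)OO
Why: Hydroxyl-directed epoxidation through the titanium alkoxide–alkyl peroxide template touches only the allylic-alcohol olefin C4=C5 (C10=C1 has no directing group), and allylic 1,3-strain between C3H2 and the C6 substituents holds H-6 in the olefin plane so that oxygen arrives on the peripheral face that carries the C6–O bond, the threo mode that sets C4 (R) and C5 (S) of the cis-epoxide.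

**Compound list**

1 | (R)-2-methylglycidol, [(2R)-2-methyloxiran-2-yl]methanol | C[C@@]1(CO)CO1 | starting material
2 | triethyl{[(2S)-2-methyloxiran-2-yl]methoxy}silane | C[C@@]1(CO[Si](CC)(CC)CC)CO1 | intermediate
3 | allylmagnesium chloride | C=CC[Mg]Cl | starting material
4 | (2S)-2-methyl-1-[(triethylsilyl)oxy]hex-5-en-2-ol | C=CCC[C@@](C)(CO[Si](CC)(CC)CC)O | intermediate
5 | 3-methylbut-2-enoyl chloride | CC(C)=CC(=O)Cl | starting material
6 | isopropenylketene (3-methylbuta-1,3-dien-1-one), not isolated | C=C(C)C=C=O | intermediate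
7 | (2S)-2-methyl-1-[(triethylsilyl)oxy]hex-5-en-2-yl 3-methylbut-3-enoate | C=CCC[C@@](C)(CO[Si](CC)(CC)CC)OC(=O)CC(C)=C | intermediate
8 | (4Z,8S)-4,8-dimethyl-8-{[(triethylsilyl)oxy]methyl}-3,6,7,8-tetrahydro-2H-oxocin-2-one | O=C1C/C(C)=C\CC[C@@](C)(CO[Si](CC)(CC)CC)O1 | intermediate
9 | (2S,5Z)-2,6-dimethyl-8-oxo-3,4,7,8-tetrahydro-2H-oxocine-2-carbaldehyde | O=C1C/C(C)=C\CC[C@@](C)(C=O)O1 | intermediate
10 | (4Z,8S)-4,8-dimethyl-8-[(E)-2-(4,4,5,5-tetramethyl-1,3,2-dioxaborolan-2-yl)ethenyl]-3,6,7,8-tetrahydro-2H-oxocin-2-one | O=C1C/C(C)=C\CC[C@@](C)(/C=C/B2OC(C)(C)C(C)(C)O2)O1 | intermediate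
11 | isobutyraldehyde (2-methylpropanal) | CC(C)C=O | starting material
12 | 1,1-dibromo-2-methylpropane | CC(C)C(Br)Br | intermediate
13 | 1,1-bis(bromozincio)-2-methylpropane (geminal dizinc reagent, titanium-activated), not isolated | CC(C)C([Zn]Br)[Zn]Br | intermediate
14 | (2Z,4Z,8S)-4,8-dimethyl-2-(2-methylpropylidene)-8-[(E)-2-(4,4,5,5-tetramethyl-1,3,2-dioxaborolan-2-yl)ethenyl]-3,6,7,8-tetrahydro-2H-oxocine | CC(C)/C=C1/C/C(C)=C\CC[C@@](C)(/C=C/B2OC(C)(C)C(C)(C)O2)O1 | intermediate
15 | (2R,3S,4Z,8Z)-5,9-dimethyl-2-(propan-2-yl)-3-(4,4,5,5-tetramethyl-1,3,2-dioxaborolan-2-yl)cyclodeca-4,8-dien-1-one | O=C1C/C(C)=C\CC/C(C)=C\[C@H](B2OC(C)(C)C(C)(C)O2)[C@@H]1C(C)C | intermediate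
16 | (1R,2R,3S,4Z,8Z)-5,9-dimethyl-2-(propan-2-yl)-3-(4,4,5,5-tetramethyl-1,3,2-dioxaborolan-2-yl)cyclodeca-4,8-dien-1-ol | O[C@@H]1C/C(C)=C\CC/C(C)=C\[C@H](B2OC(C)(C)C(C)(C)O2)[C@@H]1C(C)C | intermediate
17 | 3,4,5-trimethoxybenzoyl chloride | COc1cc(C(=O)Cl)cc(OC)c1OC | starting material
18 | (1R,2R,3S,4Z,8Z)-5,9-dimethyl-2-(propan-2-yl)-3-(4,4,5,5-tetramethyl-1,3,2-dioxaborolan-2-yl)cyclodeca-4,8-dien-1-yl 3,4,5-trimethoxybenzoate | COc1cc(C(=O)O[C@@H]2C/C(C)=C\CC/C(C)=C\[C@H](B3OC(C)(C)C(C)(C)O3)[C@@H]2C(C)C)cc(OC)c1OC | intermediate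
19 | (1R,2S,3S,4Z,8Z)-3-hydroxy-5,9-dimethyl-2-(propan-2-yl)cyclodeca-4,8-dien-1-yl 3,4,5-trimethoxybenzoate | COc1cc(C(=O)O[C@@H]2C/C(C)=C\CC/C(C)=C\[C@H](O)[C@@H]2C(C)C)cc(OC)c1OC | intermediate
20 | (1(10)Z,4R,5S,6R,7S,8R)-4,5-epoxy-6-hydroxygermacr-1(10)-en-8-yl 3,4,5-trimethoxybenzoate | COc1cc(C(=O)O[C@@H]2C/C(C)=C\CC[C@@]3(C)O[C@H]3[C@H](O)[C@@H]2C(C)C)cc(OC)c1OC | target

**Step count**

Total steps: 13. Longest linear sequence: 12 steps (steps 1–6 and 8–13; step 7 is a one-step side branch).

**Steps most likely to fail**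

Step 4 (ring-closing metathesis). Closure of the strained eight-membered lactone onto a 1,1-disubstituted olefin may lose out to intermolecular cross-metathesis (oligomer formation) or stall after the catalyst has loaded on the terminal olefin. The fallback closes the ring at the acyl C–O bond by intramolecular ketene capture, which tolerates a tertiary alcohol, and sets out from 4. Ozonolysis of the terminal olefin (O3, CH2Cl2/MeOH, −78 °C; Me2S) should give (4S)-4-hydroxy-4-methyl-5-[(triethylsilyl)oxy]pentanal F1, in equilibrium with its lactol. Wittig olefination with the ylide from (1-iodoethyl)triphenylphosphonium iodide and NaN(SiMe3)2 (THF, −78 °C) should give (2S,5Z)-6-iodo-2-methyl-1-[(triethylsilyl)oxy]hept-5-en-2-ol F2, with iodine cis to the chain. Negishi coupling with (ethoxyethynyl)zinc chloride (Pd(PPh3)4, THF, rt) should give (2S,5Z)-8-ethoxy-2,6-dimethyl-1-[(triethylsilyl)oxy]oct-5-en-7-yn-2-ol F3. Thermolysis (xylene, Bu3N, 130 °C, 1 mM) should extrude ethylene from the ethoxyalkyne to give (3Z,7S)-7-hydroxy-3,7-dimethyl-8-[(triethylsilyl)oxy]octa-1,3-dien-1-one F4, a vinylketene that the tertiary hydroxyl captures, with α-protonation keeping the (Z)-β,γ-olefin. This returns to the route at lactone 8.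

Step 8 (alkylidenation of the lactone). The low-valent titanium–zinc mixture may reduce or ring-open the hindered lactone, the Lewis-acidic medium may ionise the tertiary allylic C4–O bond, or the enol-ether geometry may not be controlled. The fallback attaches the isobutylidene group by a sulfone-based (modified Julia) olefination of the lactone and sets out from 10. S-Alkylation of 2-mercaptobenzothiazole with 1-bromo-2-methylpropane (K2CO3, DMF) gives 2-[(2-methylpropyl)sulfanyl]-1,3-benzothiazole F5, and oxidation (H2O2, (NH4)6Mo7O24 cat., EtOH) gives 2-[(2-methylpropyl)sulfonyl]-1,3-benzothiazole F6. Deprotonation of F6 with LiN(SiMe3)2 in the presence of 10 (THF, −78 °C) should give the hemiketal adduct (8S)-2-[1-(1,3-benzothiazol-2-ylsulfonyl)-2-methylpropyl]-4,8-dimethyl-8-[(E)-2-(4,4,5,5-tetramethyl-1,3,2-dioxaborolan-2-yl)ethenyl]-3,6,7,8-tetrahydro-2H-oxocin-2-ol F7 as a diastereomer mixture. DBU (THF, rt) then triggers Smiles rearrangement with loss of sulfur dioxide and benzothiazolone to the exocyclic enol ether. The (Z)-isomer would be separated on base-washed silica, and the route is rejoined at 14.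

Step 13 (directed epoxidation). Oxygen delivery through the titanium template may go to the erythro face, as metal-alkoxide-bound oxidants do with medium-ring cycloalkenols, may leak to C10=C1, or the titanium may open the tertiary epoxide. The fallback installs the epoxide earlier with a peracid, whose hydrogen-bonded transition state matches the threo geometry, at a stage where C10=C1 is deactivated as the β,γ-olefin of the C8 ketone. It sets out from 15. Oxidation of the C–B bond (H2O2, NaHCO3, THF/H2O, 0 °C) should give (2S,3S,4Z,8Z)-3-hydroxy-5,9-dimethyl-2-(propan-2-yl)cyclodeca-4,8-dien-1-one F8. Epoxidation with mCPBA (NaHCO3, CH2Cl2, −20 °C) should give (1(10)Z,4R,5S,6R,7S)-4,5-epoxy-6-hydroxygermacr-1(10)-en-8-one F9. Narasaka–Prasad reduction (Et2BOMe, NaBH4, THF/MeOH, −78 °C) should give the 1,3-syn diol (1(10)Z,4R,5S,6R,7R,8R)-4,5-epoxygermacr-1(10)-ene-6,8-diol F10. Acylation with one equivalent of 17 (DMAP, Et3N, CH2Cl2, −40 °C) at the less hindered C8 hydroxyl (C6–OH is flanked by the epoxide and hydrogen-bonded to it) then returns to the route at 20.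

**Further compounds**

F1 | step 4 | (4S)-4-hydroxy-4-methyl-5-[(triethylsilyl)oxy]pentanal | O=CCC[C@@](C)(CO[Si](CC)(CC)CC)O
F2 | step 4 | (2S,5Z)-6-iodo-2-methyl-1-[(triethylsilyl)oxy]hept-5-en-2-ol | I/C(C)=C\CC[C@@](C)(CO[Si](CC)(CC)CC)O
F3 | step 4 | (2S,5Z)-8-ethoxy-2,6-dimethyl-1-[(triethylsilyl)oxy]oct-5-en-7-yn-2-ol | CCOC#C/C(C)=C\CC[C@@](C)(CO[Si](CC)(CC)CC)O
F4 | step 4 | (3Z,7S)-7-hydroxy-3,7-dimethyl-8-[(triethylsilyl)oxy]octa-1,3-dien-1-one | O=C=C/C(C)=C\CC[C@@](C)(CO[Si](CC)(CC)CC)O
F5 | step 8 | 2-[(2-methylpropyl)sulfanyl]-1,3-benzothiazole | CC(C)CSc1nc2ccccc2s1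
F6 | step 8 | 2-[(2-methylpropyl)sulfonyl]-1,3-benzothiazole | CC(C)CS(=O)(=O)c1nc2ccccc2s1
F7 | step 8 | (8S)-2-[1-(1,3-benzothiazol-2-ylsulfonyl)-2-methylpropyl]-4,8-dimethyl-8-[(E)-2-(4,4,5,5-tetramethyl-1,3,2-dioxaborolan-2-yl)ethenyl]-3,6,7,8-tetrahydro-2H-oxocin-2-ol | CC(C)C(S(=O)(=O)c1nc2ccccc2s1)C1(O)C/C(C)=C\CC[C@@](C)(/C=C/B2OC(C)(C)C(C)(C)O2)O1
F8 | step 13 | (2S,3S,4Z,8Z)-3-hydroxy-5,9-dimethyl-2-(propan-2-yl)cyclodeca-4,8-dien-1-one | O=C1C/C(C)=C\CC/C(C)=C\[C@H](O)[C@@H]1C(C)C
F9 | step 13 | (1(10)Z,4R,5S,6R,7S)-4,5-epoxy-6-hydroxygermacr-1(10)-en-8-one | O=C1C/C(C)=C\CC[C@@]2(C)O[C@H]2[C@H](O)[C@@H]1C(C)C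
F10 | step 13 | (1(10)Z,4R,5S,6R,7R,8R)-4,5-epoxygermacr-1(10)-ene-6,8-diol | O[C@@H]1C/C(C)=C\CC[C@@]2(C)O[C@H]2[C@H](O)[C@@H]1C(C)C
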